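**Strategy.** Both arms on the anisole ring are E-ArCH2–CH=C(CH3)–C–O units. The route cuts the benzylic C1'–vinylic C2' bond of the 4'-hydroxygeranyl arm and makes it by a one-pot Zr-catalysed syn-methylalumination of a terminal (R)-propargylic silyl ether followed by Pd-catalysed alkenyl–benzyl coupling. One operation adds the C3' methyl, fixes the 2'E geometry and joins the halves, exploiting the C2'=C3'(CH3) trisubstituted alkene next to the C4' carbinol as the retron of an alkyne. The precursor pair is a benzylic bromide, itself made by the same reaction on a symmetric 2,6-bis(bromomethyl)anisole, and an eight-carbon enyne whose stereocentre comes from asymmetric transfer hydrogenation.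

Key step: step 8

Assumption: methyl 4-methoxy-3,5-dimethylbenzoate (1) is taken as a catalogue compound; locants 1'–8' number the C10 arm from its benzylic carbon.

Step 1
Reactants: 1 methyl 4-methoxy-3,5-dimethylbenzoate
Product: 2 methyl 3,5-bis(bromomethyl)-4-methoxybenzoate
Conditions: NBS (2.1 equiv), AIBN (5 mol %), PhCF3, 85 °C
Reagents that add atoms: N-bromosuccinimide, O=C1CCC(=O)N1Br
Why: Wohl–Ziegler radical bromination: the two equivalent benzylic methyl groups are the only activated C–H bonds, and the ring positions activated by OMe are all substituted, so nuclear bromination should not compete.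

Step 2
Reactants: 3 tert-butyldimethyl(prop-2-yn-1-yloxy)silane; 2 methyl 3,5-bis(bromomethyl)-4-methoxybenzoate
Product: 5 methyl 3-(bromomethyl)-5-[(2E)-4-{[tert-butyl(dimethyl)silyl]oxy}-3-methylbut-2-en-1-yl]-4-methoxybenzoate, via alkenylalane 4 (not isolated)
Conditions: 3 (1 equiv), Me3Al (2 equiv), Cp2ZrCl2 (0.2 equiv), CH2Cl2, 0 °C to rt; volatiles removed in vacuo; then 2 (3 equiv), Pd(PPh3)4 (5 mol %), THF, 0 °C to rt
Reagents that add atoms: trimethylaluminium, C[Al](C)C
Why: Negishi Zr-catalysed carboalumination followed by Pd-catalysed alkenylalane–benzyl bromide cross-coupling: syn-addition of CH3–Al across the terminal alkyne fixes the E alkene, which is transferred with retention, and a threefold excess of the symmetric dibromide 2 should hold the second coupling to a minor pathway (unreacted 2 is recovered).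

Step 3
Reactants: 6 4-methylpent-3-enoic acid
Product: 7 N-methoxy-N,4-dimethylpent-3-enamide
Conditions: CDI (1.1 equiv), CH2Cl2, 0 °C to rt; then MeNHOMe·HCl (1.2 equiv), rt
Reagents that add atoms: N,O-dimethylhydroxylamine hydrochloride, CNOC.Cl
Why: Weinreb amide formation through the acyl imidazole: activation and amidation run without strong base, so the skipped C3=C4 alkene should not move into conjugation.

Step 4
Reactants: 7 N-methoxy-N,4-dimethylpent-3-enamide
Product: 8 6-methyl-1-(trimethylsilyl)hept-5-en-1-yn-3-one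
Conditions: ethynyltrimethylsilane (1.3 equiv), n-BuLi (1.25 equiv), THF, −78 °C; then 7, −78 to −20 °C; cold 1 M HCl quench
Reagents that add atoms: ethynyltrimethylsilane, C#C[Si](C)(C)C
Why: Weinreb ketone synthesis: the lithium acetylide adds once to give a chelated tetrahedral intermediate that collapses only on acidic quench, which also protonates the released amine so that it cannot add to the ynone.

Step 5
Reactants: 8 6-methyl-1-(trimethylsilyl)hept-5-en-1-yn-3-one
Product: 9 (3R)-6-methyl-1-(trimethylsilyl)hept-5-en-1-yn-3-ol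
Conditions: Ru[(R,R)-TsDPEN](p-cymene) (preformed amido complex, 1 mol %), i-PrOH, rt
Reagents that add atoms: none
Why: Noyori asymmetric transfer hydrogenation of an alkynyl ketone: the alkynyl group takes the place of the aryl group in the six-membered Ru–H/N–H transition state, so the (R,R)-catalyst is expected to deliver hydride to the face that gives the (R)-carbinol, and the base-free conditions spare the enolisable skipped enone.

Step 6
Reactants: 9 (3R)-6-methyl-1-(trimethylsilyl)hept-5-en-1-yn-3-ol
Product: 10 tert-butyldimethyl{[(3R)-6-methyl-1-(trimethylsilyl)hept-5-en-1-yn-3-yl]oxy}silane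
Conditions: TBSCl (1.2 equiv), imidazole (2.5 equiv), DMF, rt
Reagents that add atoms: tert-butyldimethylsilyl chloride, CC(C)(C)[Si](C)(C)Cl
Why: Standard imidazole-promoted silylation of a secondary alcohol (Corey protocol), which does not touch the stereocentre.

Step 7
Reactants: 10 tert-butyldimethyl{[(3R)-6-methyl-1-(trimethylsilyl)hept-5-en-1-yn-3-yl]oxy}silane
Product: 11 tert-butyldimethyl{[(3R)-6-methylhept-5-en-1-yn-3-yl]oxy}silane
Conditions: K2CO3 (0.3 equiv), MeOH, rt
Reagents that add atoms: none
Why: Base-catalysed methanolysis (protodesilylation) of the alkynyl C–SiMe3 bond, to which the hindered O–TBS ether is inert.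

Step 8
Reactants: 11 tert-butyldimethyl{[(3R)-6-methylhept-5-en-1-yn-3-yl]oxy}silane; 5 methyl 3-(bromomethyl)-5-[(2E)-4-{[tert-butyl(dimethyl)silyl]oxy}-3-methylbut-2-en-1-yl]-4-methoxybenzoate
Product: 13 methyl 3-[(2E,4R)-4-{[tert-butyl(dimethyl)silyl]oxy}-3,7-dimethylocta-2,6-dien-1-yl]-5-[(2E)-4-{[tert-butyl(dimethyl)silyl]oxy}-3-methylbut-2-en-1-yl]-4-methoxybenzoate, via alkenylalane 12 (not isolated)
Conditions: 11 (1.2 equiv), Me3Al (2 equiv), Cp2ZrCl2 (0.25 equiv), CH2Cl2, 0 °C to rt; volatiles removed in vacuo; then 5 (1 equiv), Pd(PPh3)4 (5 mol %), THF, 0 °C to rt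
Reagents that add atoms: trimethylaluminium, C[Al](C)C
Why: Cp2ZrCl2-catalysed methylalumination adds CH3 and Al syn across the terminal C≡C of 11 with aluminium on the unsubstituted carbon, so the (1E)-alkenylalane 12 already holds the C3' methyl and the 2'E geometry; Pd(0) then inserts into the benzylic C–Br bond of 5, the alkenyl group transmetalates from aluminium in preference to methyl, and reductive elimination forms the C1'–C2' bond with retention of alkene geometry. The closest known reaction type is the Negishi one-pot carboalumination/alkenylalane–benzyl halide cross-coupling used for prenylated arenes and quinones. No ring is closed and no stereocentre is created: the (4'R) centre is carried in from 11 and cannot epimerise because C4' is never metalated or ionised. The step needs regio- and syn-selectivity in the carbometalation, secured by the steric bias of the terminal alkyne and the concerted four-centre addition, and chemoselectivity, secured by the inertness of the trisubstituted C6'=C7' alkene towards Zr/Al and by stripping excess Me3Al before the ester-bearing bromide is added.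

Step 9
Reactants: 13 methyl 3-[(2E,4R)-4-{[tert-butyl(dimethyl)silyl]oxy}-3,7-dimethylocta-2,6-dien-1-yl]-5-[(2E)-4-{[tert-butyl(dimethyl)silyl]oxy}-3-methylbut-2-en-1-yl]-4-methoxybenzoate
Product: 15 3-[(2E,4R)-4-hydroxy-3,7-dimethylocta-2,6-dien-1-yl]-5-[(2E)-4-hydroxy-3-methylbut-2-en-1-yl]-4-methoxybenzoic acid, via diol methyl ester 14 (not isolated)
Conditions: TBAF (3 equiv), THF, rt; then LiOH·H2O (5 equiv), MeOH/H2O, 40 °C; 1 M HCl to pH 3–4 at 0 °C
Reagents that add atoms: lithium hydroxide, [Li+].[OH-]
Why: Fluoride-mediated cleavage of both TBS ethers followed in the same flask by saponification of the methyl benzoate; the mild acidification should leave the allylic alcohols and the (4'R) centre untouched.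

**Compound list**

1 | methyl 4-methoxy-3,5-dimethylbenzoate | COC(=O)c1cc(C)c(OC)c(C)c1 | starting material
2 | methyl 3,5-bis(bromomethyl)-4-methoxybenzoate | COC(=O)c1cc(CBr)c(OC)c(CBr)c1 | intermediate
3 | tert-butyldimethyl(prop-2-yn-1-yloxy)silane | C#CCO[Si](C)(C)C(C)(C)C | starting material
4 | [(1E)-3-{[tert-butyl(dimethyl)silyl]oxy}-2-methylprop-1-en-1-yl]dimethylalane | C[Al](C)/C=C(\C)CO[Si](C)(C)C(C)(C)C | intermediate
5 | methyl 3-(bromomethyl)-5-[(2E)-4-{[tert-butyl(dimethyl)silyl]oxy}-3-methylbut-2-en-1-yl]-4-methoxybenzoate | COC(=O)c1cc(CBr)c(OC)c(C/C=C(\C)CO[Si](C)(C)C(C)(C)C)c1 | intermediate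
6 | 4-methylpent-3-enoic acid | CC(C)=CCC(=O)O | starting material
7 | N-methoxy-N,4-dimethylpent-3-enamide | CON(C)C(=O)CC=C(C)C | intermediate
8 | 6-methyl-1-(trimethylsilyl)hept-5-en-1-yn-3-one | C[Si](C)(C)C#CC(=O)CC=C(C)C | intermediate
9 | (3R)-6-methyl-1-(trimethylsilyl)hept-5-en-1-yn-3-ol | C[Si](C)(C)C#C[C@H](O)CC=C(C)C | intermediate
10 | tert-butyldimethyl{[(3R)-6-methyl-1-(trimethylsilyl)hept-5-en-1-yn-3-yl]oxy}silane | C[Si](C)(C)C#C[C@H](O[Si](C)(C)C(C)(C)C)CC=C(C)C | intermediate
11 | tert-butyldimethyl{[(3R)-6-methylhept-5-en-1-yn-3-yl]oxy}silane | C#C[C@H](O[Si](C)(C)C(C)(C)C)CC=C(C)C | intermediate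
12 | [(1E,3R)-3-{[tert-butyl(dimethyl)silyl]oxy}-2,6-dimethylhepta-1,5-dien-1-yl]dimethylalane | C[Al](C)/C=C(\C)[C@H](O[Si](C)(C)C(C)(C)C)CC=C(C)C | intermediate
13 | methyl 3-[(2E,4R)-4-{[tert-butyl(dimethyl)silyl]oxy}-3,7-dimethylocta-2,6-dien-1-yl]-5-[(2E)-4-{[tert-butyl(dimethyl)silyl]oxy}-3-methylbut-2-en-1-yl]-4-methoxybenzoate | COC(=O)c1cc(C/C=C(\C)CO[Si](C)(C)C(C)(C)C)c(OC)c(C/C=C(\C)[C@H](O[Si](C)(C)C(C)(C)C)CC=C(C)C)c1 | intermediate
14 | methyl 3-[(2E,4R)-4-hydroxy-3,7-dimethylocta-2,6-dien-1-yl]-5-[(2E)-4-hydroxy-3-methylbut-2-en-1-yl]-4-methoxybenzoate | COC(=O)c1cc(C/C=C(\C)CO)c(OC)c(C/C=C(\C)[C@H](O)CC=C(C)C)c1 | intermediate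
15 | 3-[(2E,4R)-4-hydroxy-3,7-dimethylocta-2,6-dien-1-yl]-5-[(2E)-4-hydroxy-3-methylbut-2-en-1-yl]-4-methoxybenzoic acid | COc1c(C/C=C(\C)CO)cc(C(=O)O)cc1C/C=C(\C)[C@H](O)CC=C(C)C | target

**Totals.** Total step count: 9. Longest linear sequence: 7 steps (steps 3, 4, 5, 6, 7, 8, 9, from acid 6).

**Steps most likely to fail**

Step 8. The methylalumination of the hindered α-silyloxy alkyne may stall or lose regiocontrol, and in the telescoped coupling methyl transfer or attack of aluminium species on the ester may compete. The fallback sets out from alkyne 11 and benzylic bromide 5 and comes back to the route at 13. Alane 12, made as in step 8, would be quenched with iodine (THF, −30 °C) and the product purified as the (1E,3R)-vinyl iodide F1, which removes any regioisomer. Bromide 5 would be converted with zinc dust and LiCl in THF into the benzylzinc bromide F2. A Pd(OAc)2/SPhos Negishi coupling of F2 with F1 in THF at rt should then give 13. The roles of nucleophile and electrophile are inverted and no aluminium reagent meets the ester.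

Step 2. Coupling at the second benzylic bromide may not be held back, and mono- and bis-adducts may prove hard to separate. The fallback sets out from alkenylalane 4 (made from 3 as in step 2) and comes back at 5. It replaces statistical differentiation by an arene whose second benzylic position is masked as an aryl bromide. Methyl 3-bromo-4-methoxy-5-methylbenzoate F3 would be brominated (NBS, AIBN, PhCF3, 85 °C) to methyl 3-bromo-5-(bromomethyl)-4-methoxybenzoate F4. Its single benzylic bromide should couple with 4 (Pd(PPh3)4, THF, rt), the ortho-substituted aryl bromide being expected to stay intact at this temperature, to give the aryl bromide F5. Stille hydroxymethylation (Bu3SnCH2OH, Pd(PPh3)4, dioxane, 90 °C) should give the benzylic alcohol F6, and Appel bromination (CBr4, PPh3, CH2Cl2, 0 °C) returns 5.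

Step 5. The skipped alkene may migrate into conjugation under the basic amido catalyst, or the facial selectivity of hydride transfer may erode. The fallback sets out from acid 6 and comes back at 9, and it builds the carbinol by enantioselective C–C bond formation so that the ynone is never made. LiAlH4 reduction (Et2O, 0 °C) should give 4-methylpent-3-en-1-ol F7, and buffered Dess–Martin oxidation (NaHCO3, CH2Cl2, 0 °C) the aldehyde 4-methylpent-3-enal F8, used crude. A Zn–ProPhenol-catalysed addition of ethynyltrimethylsilane (Me2Zn, toluene, 0 °C), with the ligand enantiomer chosen for the (R)-carbinol, should give 9 directly.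

Further compounds
F1 | step 8 | tert-butyl{[(1E,3R)-1-iodo-2,6-dimethylhepta-1,5-dien-3-yl]oxy}dimethylsilane | I/C=C(\C)[C@H](O[Si](C)(C)C(C)(C)C)CC=C(C)C
F2 | step 8 | {3-[(2E)-4-{[tert-butyl(dimethyl)silyl]oxy}-3-methylbut-2-en-1-yl]-2-methoxy-5-(methoxycarbonyl)benzyl}zinc bromide | COC(=O)c1cc(C[Zn]Br)c(OC)c(C/C=C(\C)CO[Si](C)(C)C(C)(C)C)c1
F3 | step 2 | methyl 3-bromo-4-methoxy-5-methylbenzoate | COC(=O)c1cc(C)c(OC)c(Br)c1
F4 | step 2 | methyl 3-bromo-5-(bromomethyl)-4-methoxybenzoate | COC(=O)c1cc(CBr)c(OC)c(Br)c1
F5 | step 2 | methyl 3-bromo-5-[(2E)-4-{[tert-butyl(dimethyl)silyl]oxy}-3-methylbut-2-en-1-yl]-4-methoxybenzoate | COC(=O)c1cc(C/C=C(\C)CO[Si](C)(C)C(C)(C)C)c(OC)c(Br)c1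
F6 | step 2 | methyl 3-[(2E)-4-{[tert-butyl(dimethyl)silyl]oxy}-3-methylbut-2-en-1-yl]-5-(hydroxymethyl)-4-methoxybenzoate | COC(=O)c1cc(C/C=C(\C)CO[Si](C)(C)C(C)(C)C)c(OC)c(CO)c1
F7 | step 5 | 4-methylpent-3-en-1-ol | CC(C)=CCCO
F8 | step 5 | 4-methylpent-3-enal | CC(C)=CCC=O
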